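**Retrosynthetic overview** (ring B in phthalide numbering)
1. The (S)-lactol is released last by hydrogenolysis of a bis(benzyl carbonate). Its phthalidyl carbon is fixed by an acylative dynamic kinetic resolution of the racemic lactol, which is labile through ring–chain tautomerism.
2. Seven-membered dioxepinone ring: the lactone C(=O)–O bond (mixed anhydride) is cut after the diaryl ether C–O bond (SNAr of the ring-B 4-OH on a 2-fluoro-3-formylbenzoate, ring A).
3. γ-Lactol ring on ring B: both aryl–carbon bonds (C-7a to the carbonyl carbon, C-3a to the acetal carbon) are cut at once. This leads back to a ring-B aryne and a C–O–C unit carried by an oxazole (C-2, O-1, C-5, made from Boc-valine). Forward: [4+2], loss of isobutyronitrile, C-protonation of the isobenzofuran.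
4. Enabling feature: the oxygen on acetal carbon C-3 and the phenolic oxygen on C-4 (the later diaryl ether oxygen) are peri neighbours, so one iPr2Si atom can tie the oxazole 5-oxygen to the arene. The 5- and 7-oxygens of ring B make C-3 the basic carbon of the isobenzofuran, which places the carbonyl next to the 7-OH.
5. Ring order: two purchased benzene rings; oxazolone; temporary siladioxine ring and furanone ring together (key step); dioxepinone ring last.

Key step: step 8

Assumption: the lactol (pseudo-acid) carbon, the only stereocentre, epimerises by ring–chain tautomerism in basic or protic media but is taken to hold its configuration in the solid and in cold, neutral, aprotic solution, so it is set in step 12 and uncovered last under neutral conditions.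

**Step 1**
Reactants: 1 1-fluoro-3-methoxy-5-methylbenzene
Product: 3 2-fluoro-6-methoxy-4-methylbenzaldehyde, via aryllithium 2 (not isolated)
Conditions: nBuLi, THF, −78 °C; DMF, −78 to 0 °C; aq. HCl
Reagents that add atoms: N,N-dimethylformamide CN(C)C=O
Why: Directed ortho-metalation followed by formylation, in which the proton between F and OMe is by far the most acidic and both groups hold lithium, so only this position should react.

**Step 2**
Reactants: 3 2-fluoro-6-methoxy-4-methylbenzaldehyde
Product: 4 3-bromo-2-fluoro-6-methoxy-4-methylbenzaldehyde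
Conditions: NBS, MeCN, 0 °C to rt, dark
Reagents that add atoms: N-bromosuccinimide O=C1CCC(=O)N1Br
Why: Electrophilic aromatic bromination, in which the strongest donor (OMe) directs para to C-3, a position also ortho to F and CH3 and meta to CHO, while the polar medium in the dark suppresses benzylic bromination.

**Step 3**
Reactants: 4 3-bromo-2-fluoro-6-methoxy-4-methylbenzaldehyde
Product: 5 benzyl 2-fluoro-3-formyl-4-methoxy-6-methylbenzoate
Conditions: Pd(OAc)2 (cat.), Xantphos (cat.), CO (1 atm), BnOH, Et3N, toluene, 80 °C
Reagents that add atoms: carbon monoxide [C-]#[O+]; benzyl alcohol OCc1ccccc1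
Why: Palladium-catalysed alkoxycarbonylation (Heck carbonylation) of an aryl bromide, which leaves C–F and CHO untouched, and the alkoxide-free non-polar medium should keep the activated fluoride from being displaced.

**Step 4**
Reactants: 6 N-Boc-L-valine
Product: 7 (S)-2-tert-butoxy-4-isopropyl-1,3-oxazol-5(4H)-one
Conditions: EDC·HCl, CH2Cl2, 0 °C
Reagents that add atoms: none
Why: Carbodiimide cyclodehydration of a hindered N-alkoxycarbonyl amino acid to its 2-alkoxy-5(4H)-oxazolone, a known reaction in the absence of a nucleophile, and the C-4 configuration is irrelevant because step 7 erases it.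

**Step 5**
Reactants: 8 5-bromo-2,4-dihydroxybenzaldehyde
Product: 9 2,4-bis(benzyloxy)-5-bromobenzaldehyde
Conditions: BnBr, K2CO3, DMF, 60 °C
Reagents that add atoms: benzyl bromide BrCc1ccccc1
Why: Double Williamson etherification, in which warming in DMF also alkylates the chelated 2-OH.

**Step 6**
Reactants: 9 2,4-bis(benzyloxy)-5-bromobenzaldehyde
Product: 11 2,4-bis(benzyloxy)-5-bromophenol, via aryl formate 10 (not isolated)
Conditions: mCPBA, CH2Cl2, rt; then K2CO3 (cat.), MeOH, rt
Reagents that add atoms: 3-chloroperoxybenzoic acid O=C(OO)c1cccc(Cl)c1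
Why: Baeyer–Villiger (Dakin-type) oxidation, in which the electron-rich aryl group migrates, and mild methanolysis of the formate frees the one phenol that later becomes the diaryl ether oxygen.

**Step 7**
Reactants: 11 2,4-bis(benzyloxy)-5-bromophenol; 7 (S)-2-tert-butoxy-4-isopropyl-1,3-oxazol-5(4H)-one
Product: 14 [2,4-bis(benzyloxy)-5-bromophenoxy][(2-tert-butoxy-4-isopropyl-1,3-oxazol-5-yl)oxy]diisopropylsilane, via chlorosilane 12 (not isolated), via potassium oxazololate 13 (not isolated)
Conditions: 11, iPr2SiCl2 (excess), Et3N, THF, 0 °C, volatiles removed; then 7 pre-treated with KHMDS (THF, −78 °C), −78 to 0 °C; filtered under Ar and used crude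
Reagents that add atoms: dichlorodiisopropylsilane CC(C)[Si](Cl)(Cl)C(C)C
Why: Stepwise silaketal formation, in which the hindered dichlorosilane reacts only once with the phenol and the hard potassium azlactone enolate is silylated on oxygen (the known route to 5-silyloxyoxazoles), which aromatises the ring and erases the valine stereocentre.

**Step 8**
Reactants: 14 [2,4-bis(benzyloxy)-5-bromophenoxy][(2-tert-butoxy-4-isopropyl-1,3-oxazol-5-yl)oxy]diisopropylsilane
Product: 20 rac-5,7-bis(benzyloxy)-4-hydroxy-3-methoxy-2-benzofuran-1(3H)-one, via aryllithium 15 (not isolated), via aryne 16 (not isolated), via cycloadduct 17 (not isolated), via isobenzofuran 18 (not isolated), via silicon-bridged phthalide 19 (not isolated)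
Conditions: LiTMP (from TMPH + nBuLi), THF (0.005 M), Ar, −78 °C to rt, then reflux; then HCl in MeOH, 0 to 45 °C
Reagents that add atoms: methanol CO
Why: Proposed new method: LiTMP removes the one ring proton that lies between bromine and the silyloxy oxygen, LiBr leaves at once, and aryne 16 is caught by the tethered oxazole in an intramolecular [4+2] cycloaddition across oxazole C-2 and C-5 that forms both aryl–carbon bonds in one event; on warming 17 loses isobutyronitrile by cycloreversion, and methanolic HCl protonates the 1,3-dioxygenated isobenzofuran 18 on carbon, removes isobutene and the silicon bridge and ends the sequence at the methyl pseudo-ester 20. The closest known reaction types are the benzyne–oxazole Diels–Alder/nitrile-extrusion route to isobenzofurans, the alkyne–oxazole furan synthesis, silicon-tethered aryne–furan cycloadditions and the C-protonation of silyl ketene acetals, and what is new is a 2-alkoxy-5-silyloxyoxazole serving as a C–O–C unit that already has the oxidation level of the pseudo-acid. The five-membered oxygen ring is closed by the cycloaddition itself (two C–C bonds to the carbons flanking O-1), the temporary six-membered 1,3-dioxa-2-silin ring closes in the same event because the C–O–Si–O link spans the peri distance, and the aza bridge is only transient. The two bridgehead centres of 17 vanish with the nitrile, and the acetal carbon of 20 arises by protonation of a planar furan carbon without facial control, so 20 is racemic, which is harmless because this centre is labile at the lactol stage and is fixed in step 12. The step needs the carbonyl carbon next to the 7-oxygen and the acetal carbon next to the 4-oxygen: the tether puts oxazole C-5 on the carbon beside the phenolic oxygen, and protonation at that carbon is favoured because the resulting tert-butoxy dioxocarbenium ion is conjugated with the ortho and para benzyloxy groups, whereas the alternative ion has only one silyloxy donor. The tether and the high dilution also keep the very reactive 18 from meeting a second aryne.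

**Step 9**
Reactants: 20 rac-5,7-bis(benzyloxy)-4-hydroxy-3-methoxy-2-benzofuran-1(3H)-one; 5 benzyl 2-fluoro-3-formyl-4-methoxy-6-methylbenzoate
Product: 21 rac-benzyl 2-{[5,7-bis(benzyloxy)-3-methoxy-1-oxo-1,3-dihydro-2-benzofuran-4-yl]oxy}-3-formyl-4-methoxy-6-methylbenzoate
Conditions: K2CO3, DMF, 60 °C
Reagents that add atoms: none
Why: Nucleophilic aromatic substitution (addition–elimination), in which the fluoride of 5 is activated by an ortho formyl and an ortho ester group, 20 offers a single free phenol, and the lactone acetal, benzyl ethers and aldehyde tolerate K2CO3 in DMF.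

**Step 10**
Reactants: 21 rac-diaryl ether benzyl ester
Product: 22 rac-2-[(5,7-dihydroxy-3-methoxy-1-oxo-1,3-dihydro-2-benzofuran-4-yl)oxy]-3-formyl-4-methoxy-6-methylbenzoic acid
Conditions: H2 (1 atm), Pd/C, EtOAc–THF, rt, stopped after three equivalents of H2
Reagents that add atoms: none
Why: Catalytic hydrogenolysis, in which the two aryl benzyl ethers and the benzyl ester are cleaved faster than the hindered aryl aldehyde or the phthalidyl C–O bonds are reduced.

**Step 11**
Reactants: 22 rac-seco acid
Product: 24 rac-1,4-dihydroxy-10-methoxy-8-methyl-3,7-dioxo-1,3-dihydro-7H-isobenzofuro[4,5-b][1,4]benzodioxepine-11-carbaldehyde, via depsidone methyl pseudo-ester 23 (not isolated)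
Conditions: (CF3CO)2O, toluene, 0 °C to rt; then TFA–H2O, 50 °C
Reagents that add atoms: water O
Why: Mixed-anhydride lactonisation, the standard closure of 2-(2-hydroxyaryloxy)benzoic acids to depsidones, can reach only the 5-OH (seven-membered ring, the chelated 7-OH is out of reach) and runs without base so that no Smiles migration of the activated ring A can occur, after which aqueous acid hydrolyses the methyl pseudo-ester and any aryl trifluoroacetate.

**Step 12**
Reactants: 24 rac-lactol
Product: 25 (1R)-1,4-bis{[(benzyloxy)carbonyl]oxy}-10-methoxy-8-methyl-3,7-dioxo-1,3-dihydro-7H-isobenzofuro[4,5-b][1,4]benzodioxepine-11-carbaldehyde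
Conditions: dibenzyl dicarbonate (2.5 equiv), chiral bicyclic-imidazole acyl-transfer catalyst (10 mol %, the enantiomer matched to the (S)-lactol), iPr2NEt (cat.), toluene, −20 °C; recrystallisation
Reagents that add atoms: dibenzyl dicarbonate O=C(OCc1ccccc1)OC(=O)OCc1ccccc1
Why: Acylative dynamic kinetic resolution of a 3-hydroxyphthalide, in which the lactol enantiomers interconvert through the ring-opened 2-formylbenzoate under amine catalysis while the chiral catalyst carbonates the (S)-lactol faster, so that under catalyst control the whole racemate should be funnelled into one phthalidyl carbonate (R only because the CIP priorities change), the phenol being carbonated too without stereochemical consequence.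

**Step 13**
Reactants: 25 (1R)-bis(benzyl carbonate)
Product: 26 (1S)-1,4-dihydroxy-10-methoxy-8-methyl-3,7-dioxo-1,3-dihydro-7H-isobenzofuro[4,5-b][1,4]benzodioxepine-11-carbaldehyde (target)
Conditions: H2 (1 atm), Pd/C, EtOAc, 0 °C, short contact; filtered and concentrated cold
Reagents that add atoms: none
Why: Hydrogenolysis cleaves only the two benzyl–oxygen bonds and the carbonic half-esters lose CO2 on their own, so no bond to the stereocentre is touched, and in a neutral, aprotic, cold medium the (S)-lactol should be released with retention.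

**Compound list**
1 | 1-fluoro-3-methoxy-5-methylbenzene | COc1cc(C)cc(F)c1 | starting material
2 | (2-fluoro-6-methoxy-4-methylphenyl)lithium | COc1cc(C)cc(F)c1[Li] | intermediate
3 | 2-fluoro-6-methoxy-4-methylbenzaldehyde | COc1cc(C)cc(F)c1C=O | intermediate
4 | 3-bromo-2-fluoro-6-methoxy-4-methylbenzaldehyde | COc1cc(C)c(Br)c(F)c1C=O | intermediate
5 | benzyl 2-fluoro-3-formyl-4-methoxy-6-methylbenzoate | COc1cc(C)c(C(=O)OCc2ccccc2)c(F)c1C=O | intermediate
6 | N-Boc-L-valine | CC(C)[C@H](NC(=O)OC(C)(C)C)C(=O)O | starting material
7 | (S)-2-tert-butoxy-4-isopropyl-1,3-oxazol-5(4H)-one | CC(C)[C@@H]1N=C(OC(C)(C)C)OC1=O | intermediate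
8 | 5-bromo-2,4-dihydroxybenzaldehyde | O=Cc1cc(Br)c(O)cc1O | starting material
9 | 2,4-bis(benzyloxy)-5-bromobenzaldehyde | O=Cc1cc(Br)c(OCc2ccccc2)cc1OCc1ccccc1 | intermediate
10 | 2,4-bis(benzyloxy)-5-bromophenyl formate | O=COc1cc(Br)c(OCc2ccccc2)cc1OCc1ccccc1 | intermediate
11 | 2,4-bis(benzyloxy)-5-bromophenol | Oc1cc(Br)c(OCc2ccccc2)cc1OCc1ccccc1 | intermediate
12 | [2,4-bis(benzyloxy)-5-bromophenoxy]chlorodiisopropylsilane | CC(C)[Si](Cl)(C(C)C)Oc1cc(Br)c(OCc2ccccc2)cc1OCc1ccccc1 | intermediate
13 | potassium 2-tert-butoxy-4-isopropyl-1,3-oxazol-5-olate | CC(C)c1nc(OC(C)(C)C)oc1[O-].[K+] | intermediate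
14 | [2,4-bis(benzyloxy)-5-bromophenoxy][(2-tert-butoxy-4-isopropyl-1,3-oxazol-5-yl)oxy]diisopropylsilane | CC(C)c1nc(OC(C)(C)C)oc1O[Si](C(C)C)(C(C)C)Oc1cc(Br)c(OCc2ccccc2)cc1OCc1ccccc1 | intermediate
15 | 6-lithio derivative of 14 (Li between the O–Si and Br carbons) | CC(C)c1nc(OC(C)(C)C)oc1O[Si](C(C)C)(C(C)C)Oc1c([Li])c(Br)c(OCc2ccccc2)cc1OCc1ccccc1 | intermediate
16 | aryne from 15 (5,6-didehydro, flanked by O–Si and OBn) | CC(C)c1nc(OC(C)(C)C)oc1O[Si](C(C)C)(C(C)C)OC1=C(OCc2ccccc2)C=C(OCc2ccccc2)C#C1 | intermediate
17 | rac-6,8-bis(benzyloxy)-1-tert-butoxy-3-isopropyl-1,4-epoxy-1,4-dihydroisoquinoline with a 4-O–Si(iPr)2–O-5 bridge | CC(C)C1=NC2(OC(C)(C)C)OC13O[Si](C(C)C)(C(C)C)Oc4c(OCc5ccccc5)cc(OCc5ccccc5)c2c43 | intermediate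
18 | 5,7-bis(benzyloxy)-1-tert-butoxyisobenzofuran with a 3-O–Si(iPr)2–O-4 bridge | CC(C)(C)Oc1oc2O[Si](C(C)C)(C(C)C)Oc3c(OCc4ccccc4)cc(OCc4ccccc4)c1c23 | intermediate
19 | rac-5,7-bis(benzyloxy)phthalide with a 3-O–Si(iPr)2–O-4 bridge | O=C1OC2O[Si](C(C)C)(C(C)C)Oc3c(OCc4ccccc4)cc(OCc4ccccc4)c1c23 | intermediate
20 | rac-5,7-bis(benzyloxy)-4-hydroxy-3-methoxy-2-benzofuran-1(3H)-one | COC1OC(=O)c2c1c(O)c(OCc1ccccc1)cc2OCc1ccccc1 | intermediate
21 | rac-benzyl 2-{[5,7-bis(benzyloxy)-3-methoxy-1-oxo-1,3-dihydro-2-benzofuran-4-yl]oxy}-3-formyl-4-methoxy-6-methylbenzoate | COc1cc(C)c(C(=O)OCc2ccccc2)c(Oc2c(OCc3ccccc3)cc(OCc3ccccc3)c3c2C(OC)OC3=O)c1C=O | intermediate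
22 | rac-2-[(5,7-dihydroxy-3-methoxy-1-oxo-1,3-dihydro-2-benzofuran-4-yl)oxy]-3-formyl-4-methoxy-6-methylbenzoic acid | COc1cc(C)c(C(=O)O)c(Oc2c(O)cc(O)c3c2C(OC)OC3=O)c1C=O | intermediate
23 | rac-4-hydroxy-1,10-dimethoxy-8-methyl-3,7-dioxo-1,3-dihydro-7H-isobenzofuro[4,5-b][1,4]benzodioxepine-11-carbaldehyde | COc1cc(C)c2c(c1C=O)Oc1c(cc(O)c3c1C(OC)OC3=O)OC2=O | intermediate
24 | rac-1,4-dihydroxy-10-methoxy-8-methyl-3,7-dioxo-1,3-dihydro-7H-isobenzofuro[4,5-b][1,4]benzodioxepine-11-carbaldehyde | COc1cc(C)c2c(c1C=O)Oc1c(cc(O)c3c1C(O)OC3=O)OC2=O | intermediate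
25 | (1R)-1,4-bis{[(benzyloxy)carbonyl]oxy} derivative of 24 (same spatial arrangement at C-1 as the target) | COc1cc(C)c2c(c1C=O)Oc1c(cc(OC(=O)OCc4ccccc4)c3c1[C@@H](OC(=O)OCc1ccccc1)OC3=O)OC2=O | intermediate
26 | (1S)-1,4-dihydroxy-10-methoxy-8-methyl-3,7-dioxo-1,3-dihydro-7H-isobenzofuro[4,5-b][1,4]benzodioxepine-11-carbaldehyde | COc1cc(C)c2c(c1C=O)Oc1c(cc(O)c3c1[C@@H](O)OC3=O)OC2=O | target

**Total step count:** 13.
**Longest linear sequence:** 9 steps (from 8 through steps 5–13).

**Steps most likely to fail**

1. Step 8 (new method).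
   - What may go wrong:
     - [2+2] addition or C-4 arylation at the silyl ketene acetal part of the oxazole instead of the [4+2] mode;
     - oxygen-to-carbon silyl migration in the aryllithium before bromide loss;
     - sluggish nitrile extrusion;
     - protonation at the wrong furan carbon.
   - Fallback with known chemistry, from 11 back to 20:
     - The phenol would be protected (MOMCl, iPr2NEt) as 1,5-bis(benzyloxy)-2-bromo-4-(methoxymethoxy)benzene F1.
     - Bromine–lithium exchange (nBuLi, −78 °C) and quenching with diethylcarbamoyl chloride would give 2,4-bis(benzyloxy)-N,N-diethyl-5-(methoxymethoxy)benzamide F2.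
     - Directed ortho-metalation (sBuLi, TMEDA, −78 °C) at the carbon between the amide and the OMOM group, followed by DMF, would give 4,6-bis(benzyloxy)-N,N-diethyl-2-formyl-3-(methoxymethoxy)benzamide F3.
     - Methanolic HCl at reflux would cleave the MOM group and, with participation of the neighbouring aldehyde, the amide, to give 20.

2. Step 12.
   - What may go wrong: too small a rate difference between the lactol enantiomers, racemisation slower than acylation, or uncatalysed background carbonation, each of which erodes the enantiomeric purity.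
   - Fallback with an auxiliary instead of a catalyst, from 24 to 26:
     - Acid-catalysed acetalisation with (S)-1-phenylethanol (CSA, toluene, 4 Å sieves) would give the (1S)-1-[(S)-1-phenylethoxy] acetal F4 and its (1R) epimer F5.
     - The two would be separated by crystallisation or chromatography.
     - F5 would be returned to the same acid conditions, where it re-equilibrates through the oxocarbenium ion.
     - Hydrogenolysis of F4 (H2, Pd/C, EtOAc, 0 °C) cleaves the benzylic C–O bond of the auxiliary only and would give 26 directly.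

3. Step 9.
   - What may go wrong: slow substitution because both partners are di-ortho-substituted, so that attack of the phenoxide on the ester or aldehyde carbonyl and decomposition on long heating compete.
   - Fallback that makes the C–O bond intramolecularly, from 20 and 5 back to 23:
     - Hydrogenolysis of 20 would give 4,5,7-trihydroxy-3-methoxy-2-benzofuran-1(3H)-one F6.
     - Hydrogenolysis of 5 would give 2-fluoro-3-formyl-4-methoxy-6-methylbenzoic acid F7.
     - Carbodiimide esterification (EDC, cat. DMAP) at the least hindered and most acidic 5-OH would give the depside F8.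
     - Cs2CO3 in DMF would close the seven-membered ring by intramolecular SNAr to 23, which continues with the aqueous-acid stage of step 11.

**Further compounds**
F1 | step 8 | 1,5-bis(benzyloxy)-2-bromo-4-(methoxymethoxy)benzene | COCOc1cc(Br)c(OCc2ccccc2)cc1OCc1ccccc1
F2 | step 8 | 2,4-bis(benzyloxy)-N,N-diethyl-5-(methoxymethoxy)benzamide | CCN(CC)C(=O)c1cc(OCOC)c(OCc2ccccc2)cc1OCc1ccccc1
F3 | step 8 | 4,6-bis(benzyloxy)-N,N-diethyl-2-formyl-3-(methoxymethoxy)benzamide | CCN(CC)C(=O)c1c(C=O)c(OCOC)c(OCc2ccccc2)cc1OCc1ccccc1
F4 | step 12 | (1S)-4-hydroxy-10-methoxy-8-methyl-3,7-dioxo-1-[(S)-1-phenylethoxy]-1,3-dihydro-7H-isobenzofuro[4,5-b][1,4]benzodioxepine-11-carbaldehyde | COc1cc(C)c2c(c1C=O)Oc1c(cc(O)c3c1[C@@H](O[C@@H](C)c1ccccc1)OC3=O)OC2=O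
F5 | step 12 | (1R) epimer of F4 | COc1cc(C)c2c(c1C=O)Oc1c(cc(O)c3c1[C@H](O[C@@H](C)c1ccccc1)OC3=O)OC2=O
F6 | step 9 | rac-4,5,7-trihydroxy-3-methoxy-2-benzofuran-1(3H)-one | COC1OC(=O)c2c1c(O)c(O)cc2O
F7 | step 9 | 2-fluoro-3-formyl-4-methoxy-6-methylbenzoic acid | COc1cc(C)c(C(=O)O)c(F)c1C=O
F8 | step 9 | rac-4,7-dihydroxy-3-methoxy-1-oxo-1,3-dihydro-2-benzofuran-5-yl 2-fluoro-3-formyl-4-methoxy-6-methylbenzoate | COc1cc(C)c(C(=O)Oc2cc(O)c3c(c2O)C(OC)OC3=O)c(F)c1C=O
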